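Everything rests on cutting two bonds at the adjacent quaternary carbons of ring B: C10–C20, which belongs to the δ-lactone bridging ring A, and C9–O, which belongs to the spiro tetrahydrofuran (labdane numbering). These bonds are trans-diaxial, the mark of anti addition to a C9=C10 olefin. In one cationic operation a CH2+ unit held on the C19 carboxylate adds to C10 from the upper face and the C13 hydroxyl of the side-chain lactone captures C9 from below, closing two rings and setting both centres. The precursor is a Δ9(10)-octalin with the C19 chloromethyl ester, a 6β-silyl ether, the 8α-methyl group and the (S)-hydroxy lactone arm.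

Key step: step 18

Remark on numbering: all bicyclic compounds carry labdane locants (ring A = C1–C5 and C10; ring B = C5–C10; C17 on C8; C18 and C19 on C4; C20 on C10; C11–C16 in the side chain). β is the face that carries C20 in the target, α the opposite face.

Assumption: the (S)-oxazaborolidinium catalyst of step 3 is taken to expose the quinone face that leads to 5; if its facial sense is the reverse, the (R)-catalyst gives 5 under the same conditions.

Remark: C8 is trigonal in 13, is left undefined in 14 and 15, and is fixed in step 9.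

Step 1
Reactants: 1 (E)-pent-2-en-4-yn-1-ol
Product: 2 triethylsilyl ether of 1
Conditions: Et3SiCl, imidazole, CH2Cl2, 0 °C
Reagents that add atoms: chlorotriethylsilane, CC[Si](Cl)(CC)CC
Why: Silyl ether formation from a primary alcohol with a chlorosilane and imidazole is a routine protection and should leave the enyne untouched.

Step 2
Reactants: 2 triethylsilyl ether of 1
Product: 3 (2E,4E)-1-silyloxy-5-silyl diene
Conditions: Et3SiH, PtCl2 (1 mol %), XPhos (2 mol %), THF, 50 °C
Reagents that add atoms: triethylsilane, CC[SiH](CC)CC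
Why: Platinum-catalysed alkyne hydrosilylation with a bulky phosphine should add Si–H syn and anti-Markovnikov to the terminal triple bond, which fixes the new olefin as (E) and gives the (E,E)-1-silyl diene without touching the existing (E)-alkene.

Step 3
Reactants: 3 (2E,4E)-1-silyloxy-5-silyl diene; 4 2-methyl-1,4-benzoquinone
Product: 5 cis-fused endo adduct
Conditions: (S)-3,3-diphenyl-1-(2-methylphenyl)tetrahydro-1H,3H-pyrrolo[1,2-c][1,3,2]oxazaborole (20 mol %), HNTf2 (18 mol %), CH2Cl2, −78 °C
Reagents that add atoms: none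
Why: The enantioselective Diels–Alder reaction under chiral oxazaborolidinium catalysis should engage the unsubstituted quinone double bond through an endo transition state in which the catalyst binds the more basic C6 carbonyl (vinylogous to the methyl group), so that the silyl-bearing diene terminus bonds to C10 and the oxymethyl-bearing terminus to C5, the endo rule making H1, H4, H5 and H10 mutually cis (C19 trans to H5) and the catalyst face fixing the absolute configuration at C5 and C4.

Step 4
Reactants: 5 cis-fused endo adduct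
Product: 7 ene-triol, via diol silyl ether 6 (not isolated)
Conditions: NaBH4, CeCl3·7H2O, MeOH, −78 °C; then pyridinium p-toluenesulfonate (0.3 equiv), rt
Reagents that add atoms: none
Why: Luche reduction should deliver hydride 1,2 to both enone carbonyls from the convex face of the cis-fused bicycle (the face of H5 and H10), which sets the 6β-hydroxyl (and a 9β-hydroxyl that is oxidised later), and the acidic methanol then removes only the primary O-triethylsilyl group.

Step 5
Reactants: 7 ene-triol
Product: 9 hydroxy ene lactone, via lactol 8 (not isolated)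
Conditions: [Cu(MeCN)4]OTf (10 mol %), 2,2′-bipyridine (10 mol %), TEMPO (10 mol %), N-methylimidazole (20 mol %), air, MeCN, rt
Reagents that add atoms: none
Why: Aerobic copper/nitroxyl alcohol oxidation is selective for the primary hydroxyl, and the oxidised carbon is trapped by the adjacent cis 6β-hydroxyl as five-membered lactol 8, which is oxidised on to the γ-lactone while the secondary allylic hydroxyl at C9 is left alone.

Step 6
Reactants: 9 hydroxy ene lactone
Product: 11 C4-methyl hydroxy ene lactone, via dilithio dianion 10 (not isolated)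
Conditions: LiN(i-Pr)2 (2.3 equiv), THF, −78 °C; MeI, −78 → −30 °C; H2O
Reagents that add atoms: iodomethane, CI
Why: Enolate alkylation of dianion 10 should take place at the α-carbon C4 from the face of H5, the only approach that keeps the γ-lactone cis-fused to ring A, so that the new methyl group (C18) is α and C19 stays β.

Step 7
Reactants: 11 C4-methyl hydroxy ene lactone
Product: 12 enone lactone
Conditions: MnO2 (excess), CH2Cl2, rt
Reagents that add atoms: none
Why: MnO2 oxidation is selective for the allylic C9 alcohol and should give the enone without affecting the lactone or the allylsilane.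

Step 8
Reactants: 12 enone lactone
Product: 14 keto lactone (C8 epimers), via lithium enolate 13 (not isolated)
Conditions: LiBH(s-Bu)3 (1.1 equiv), THF, −78 °C; AcOH
Reagents that add atoms: none
Why: Conjugate reduction of the 2-methylcyclohexenone unit by the hindered borohydride and protonation of enolate 13 should saturate C7–C8; the configuration at C8 is not controlled here and is settled in step 9.

Step 9
Reactants: 14 keto lactone (C8 epimers)
Product: 16 Δ1(10)-enone lactone, via β,γ-enone 15 (not isolated)
Conditions: CF3CO2H, CH2Cl2, 0 °C → rt; concentrate; then DBU (0.3 equiv), PhMe, rt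
Reagents that add atoms: none
Why: Protodesilylation of the allylsilane (SE2′) moves the ring A double bond to C1=C2, and base-mediated conjugation of 15 then gives the Δ1(10)-enone while C8 epimerises under the same basic conditions to the equatorial 8α-methyl isomer, which avoids a syn-axial clash with the axial 6β-oxygen on the conformationally anchored ring B.

Step 10
Reactants: 16 Δ1(10)-enone lactone
Product: 18 bis-silylated enone, via lithium carboxylate 17 (not isolated)
Conditions: LiOH·H2O (1.2 equiv), THF/H2O, 40 °C; evaporate, dry (PhMe azeotrope); then TBSOTf (3 equiv), 2,6-lutidine, CH2Cl2, −78 → 0 °C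
Reagents that add atoms: lithium hydroxide, [Li+].[OH-]; tert-butyldimethylsilyl trifluoromethanesulfonate, CC(C)(C)[Si](C)(C)OS(=O)(=O)C(F)(F)F
Why: Saponification of the γ-lactone gives carboxylate 17, which as its lithium salt does not relactonise, and silylation with the silyl triflate then caps the 6β-hydroxyl as its ether and the carboxylate as a labile silyl ester, with no new stereocentre and C8 remaining in its thermodynamically preferred configuration.

Step 11
Reactants: 18 bis-silylated enone
Product: 20 enol triflate, via lithium enolate 19 (not isolated)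
Conditions: LiBH(s-Bu)3 (1.2 equiv), THF, −78 °C; then N-(5-chloropyridin-2-yl)-1,1,1-trifluoro-N-(trifluoromethylsulfonyl)methanesulfonamide, −78 → 0 °C; H2O
Reagents that add atoms: N-(5-chloropyridin-2-yl)-1,1,1-trifluoro-N-(trifluoromethylsulfonyl)methanesulfonamide, FC(F)(F)S(=O)(=O)N(c1ccc(Cl)cn1)S(=O)(=O)C(F)(F)F
Why: Conjugate reduction of the s-cis Δ1(10)-enone places hydride on C1 and gives the C9=C10 enolate 19 regiospecifically, and O-sulfonylation with the pyridyl triflimide converts it into the tetrasubstituted enol triflate without disturbing C8.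

Step 12
Reactants: 21 (S)-malic acid
Product: 22 cis-dioxolanone acid
Conditions: t-BuCHO, TsOH·H2O (cat.), H2SO4 (cat.), pentane, reflux, water separator
Reagents that add atoms: 2,2-dimethylpropanal, CC(C)(C)C=O
Why: Acid-catalysed acetalisation of the α-hydroxy acid unit with pivalaldehyde (self-regeneration of stereocentres) gives the cis-dioxolanone, the acetal centre being set under thermodynamic control cis to the acetic acid arm while the future C13 is untouched.

Step 13
Reactants: 22 cis-dioxolanone acid; 23 phenyl vinyl sulfoxide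
Product: 25 sulfinylethyl dioxolanone acid, via dilithio dianion 24 (not isolated)
Conditions: LiN(SiMe3)2 (2.2 equiv), THF, −78 °C; 23, −78 → −30 °C; AcOH
Reagents that add atoms: phenyl vinyl sulfoxide 23, C=CS(=O)c1ccccc1
Why: Michael addition of dianion 24 to the vinyl sulfoxide should occur anti to the tert-butyl group, so that the new two-carbon arm takes the place of the former hydrogen and the configuration of the future C13 is retained.

Step 14
Reactants: 25 sulfinylethyl dioxolanone acid
Product: 26 vinyl dioxolanone acid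
Conditions: CaCO3, PhMe, 110 °C
Reagents that add atoms: none
Why: Thermal syn-elimination of the sulfoxide can only involve the hydrogens of the CH2 next to the quaternary carbon and therefore should give the vinyl group (the future C11 and C12).

Step 15
Reactants: 26 vinyl dioxolanone acid
Product: 29 vinyl hydroxy lactone, via mixed anhydride 27 (not isolated), via hydroxyethyl dioxolanone 28 (not isolated)
Conditions: i-BuOCOCl, N-methylmorpholine, THF, −15 °C; then NaBH4, H2O, 0 °C; aq. citric acid
Reagents that add atoms: none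
Why: Borohydride reduction of mixed anhydride 27 is chemoselective for the acetic acid arm (no hydroboration of the vinyl group), and primary alcohol 28 lactonises onto the dioxolanone carbonyl with loss of pivalaldehyde, which leaves C13 untouched and gives two different arms so that no degenerate translactonisation can racemise it.

Step 16
Reactants: 29 vinyl hydroxy lactone; 20 enol triflate
Product: 32 seco acid, via alkylborane 30 (not isolated), via silyl ester 31 (not isolated)
Conditions: 29, 9-BBN (2.5 equiv), THF, 0 °C → rt; then 20, Pd(dppf)Cl2·CH2Cl2 (10 mol %), AsPh3 (10 mol %), Cs2CO3, DMF/THF/H2O, rt; 10% aq. citric acid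
Reagents that add atoms: none
Why: Anti-Markovnikov hydroboration of the vinyl group followed by B-alkyl Suzuki–Miyaura coupling with the enol triflate forms the C9–C11 bond, and the silyl ester is hydrolysed by the aqueous carbonate and the citric acid work-up, neither operation touching a stereocentre.

Step 17
Reactants: 32 seco acid; 33 chloromethyl chlorosulfate
Product: 34 chloromethyl ester (cascade precursor)
Conditions: NaHCO3, Bu4NHSO4 (10 mol %), CH2Cl2/H2O, 0 °C → rt
Reagents that add atoms: chloromethyl chlorosulfate 33, ClCOS(=O)(=O)Cl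
Why: O-Alkylation of the carboxylate with chloromethyl chlorosulfate under phase-transfer conditions is a standard way to chloromethyl esters and is insensitive to the hindrance at C4 because the bond is formed at oxygen.

Step 18
Reactants: 34 chloromethyl ester (cascade precursor)
Product: 37 6-O-silyl ether of the target, via acyloxymethyl cation 35 (not isolated), via C9 cation 36 (not isolated)
Conditions: AgOTf (1.5 equiv), 2,6-di-tert-butyl-4-methylpyridine (2 equiv), 4 Å molecular sieves, CH2Cl2, −40 → 0 °C, dark
Reagents that add atoms: none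
Why: Proposed new method: AgOTf abstracts chloride from the chloromethyl ester to give the acyloxy-stabilised methylene cation 35, which the axial C19 carboxylate holds above C10, so that the electron-rich tetrasubstituted C9=C10 olefin attacks it and the resulting tertiary cation 36 is captured by the C13 hydroxyl with loss of a proton to the pyridine base. The closest known reaction type is the Prins cyclisation of an oxocarbenium ion onto an olefin with trapping by a tethered hydroxyl, together with the use of acyloxymethyl halides as formaldehyde-cation equivalents. The δ-lactone closes 6-exo-trig (C20 to C10, the tether being too short for any other ring), and the tetrahydrofuran closes by five-membered attack of oxygen on C9 (5-exo with respect to the former olefin). C10 is controlled by the C4 stereocentre, because the one-atom C5 bridge forces C19 and C20 onto the same β face, and C9 is controlled by anti addition, the oxygen entering axially from the α face opposite the new C10–C20 bond so that C11 becomes equatorial. The step needs C-alkylation at C10 in preference to proton loss, O-alkylation or acid-induced protonation of the olefin, and the intramolecular six-membered delivery, the poor nucleophilicity of the hindered silyl ether and the buffering of triflic acid by the hindered pyridine secure this.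

Step 19
Reactants: 37 6-O-silyl ether of the target
Product: 38 target CNP0393616.1
Conditions: HF·pyridine, pyridine, THF, 0 °C → rt
Reagents that add atoms: none
Why: Fluoride-mediated cleavage of the silyl ether with buffered HF·pyridine should free the 6β-hydroxyl without opening either lactone or promoting acyl migration from O20 to O6.

Compound list

1 | (E)-pent-2-en-4-yn-1-ol | C#C/C=C/CO | starting material
2 | triethyl[(E)-pent-2-en-4-yn-1-yloxy]silane | C#C/C=C/CO[Si](CC)(CC)CC | intermediate
3 | triethyl{[(2E,4E)-5-(triethylsilyl)penta-2,4-dien-1-yl]oxy}silane | CC[Si](CC)(CC)/C=C/C=C/CO[Si](CC)(CC)CC | intermediate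
4 | 2-methyl-1,4-benzoquinone | CC1=CC(=O)C=CC1=O | starting material
5 | 8-methyl-1β-(triethylsilyl)-4β-[(triethylsilyloxy)methyl]-5α,10α-bicyclo[4.4.0]deca-2,7-diene-6,9-dione (endo adduct; H1, H4, H5, H10 all α) | CC1=CC(=O)[C@@H]2[C@H](C1=O)[C@H]([Si](CC)(CC)CC)C=C[C@@H]2CO[Si](CC)(CC)CC | intermediate
6 | 8-methyl-1β-(triethylsilyl)-4β-[(triethylsilyloxy)methyl]-5α,10α-bicyclo[4.4.0]deca-2,7-diene-6β,9β-diol | CC1=C[C@@H](O)[C@@H]2[C@H]([C@H]1O)[C@H]([Si](CC)(CC)CC)C=C[C@@H]2CO[Si](CC)(CC)CC | intermediate
7 | 4β-(hydroxymethyl)-8-methyl-1β-(triethylsilyl)-5α,10α-bicyclo[4.4.0]deca-2,7-diene-6β,9β-diol | CC1=C[C@@H](O)[C@@H]2[C@H]([C@H]1O)[C@H]([Si](CC)(CC)CC)C=C[C@@H]2CO | intermediate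
8 | cyclic hemiacetal between C19 and the 6β-oxygen of the C19 aldehyde of 7 (both C19 epimers) | CC1=C[C@H]2OC(O)[C@H]3C=C[C@@H]([Si](CC)(CC)CC)[C@@H]([C@H]1O)[C@@H]23 | intermediate
9 | 9β-hydroxy-8-methyl-1β-(triethylsilyl)-5α,10α-bicyclo[4.4.0]deca-2,7-diene-4β-carboxylic acid 19,6β-lactone (H4 α) | CC1=C[C@H]2OC(=O)[C@H]3C=C[C@@H]([Si](CC)(CC)CC)[C@@H]([C@H]1O)[C@@H]23 | intermediate
10 | dilithium salt of 9 (C9 alkoxide, C4=C19 lactone enolate) | CC1=C[C@H]2OC([O-])=C3C=C[C@@H]([Si](CC)(CC)CC)[C@@H]([C@H]1[O-])[C@@H]23.[Li+].[Li+] | intermediate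
11 | 9β-hydroxy-4α,8-dimethyl-1β-(triethylsilyl)-5α,10α-bicyclo[4.4.0]deca-2,7-diene-4β-carboxylic acid 19,6β-lactone | CC1=C[C@H]2OC(=O)[C@@]3(C)C=C[C@@H]([Si](CC)(CC)CC)[C@@H]([C@H]1O)[C@@H]23 | intermediate
12 | 4α,8-dimethyl-9-oxo-1β-(triethylsilyl)-5α,10α-bicyclo[4.4.0]deca-2,7-diene-4β-carboxylic acid 19,6β-lactone | CC1=C[C@H]2OC(=O)[C@@]3(C)C=C[C@@H]([Si](CC)(CC)CC)[C@@H](C1=O)[C@@H]23 | intermediate
13 | lithium C8=C9 enolate formed from 12 by hydride addition at C7 | CC=1C[C@H]2OC(=O)[C@@]3(C)C=C[C@@H]([Si](CC)(CC)CC)[C@@H](C=1[O-])[C@@H]23.[Li+] | intermediate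
14 | 4α,8-dimethyl-9-oxo-1β-(triethylsilyl)-5α,10α-bicyclo[4.4.0]dec-2-ene-4β-carboxylic acid 19,6β-lactone (both C8 epimers) | CC1C[C@H]2OC(=O)[C@@]3(C)C=C[C@@H]([Si](CC)(CC)CC)[C@@H](C1=O)[C@@H]23 | intermediate
15 | 4α,8-dimethyl-9-oxo-5α,10α-bicyclo[4.4.0]dec-1-ene-4β-carboxylic acid 19,6β-lactone (both C8 epimers) | CC1C[C@H]2OC(=O)[C@@]3(C)CC=C[C@@H](C1=O)[C@@H]23 | intermediate
16 | 4α,8α-dimethyl-9-oxo-5α-bicyclo[4.4.0]dec-1(10)-ene-4β-carboxylic acid 19,6β-lactone | C[C@@H]1C[C@H]2OC(=O)[C@@]3(C)CCC=C(C1=O)[C@@H]23 | intermediate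
17 | lithium 6β-hydroxy-4α,8α-dimethyl-9-oxo-5α-bicyclo[4.4.0]dec-1(10)-ene-4β-carboxylate | C[C@@H]1C[C@@H](O)[C@@H]2C(=CCC[C@]2(C)C(=O)[O-])C1=O.[Li+] | intermediate
18 | tert-butyldimethylsilyl 6β-(tert-butyldimethylsilyloxy)-4α,8α-dimethyl-9-oxo-5α-bicyclo[4.4.0]dec-1(10)-ene-4β-carboxylate | C[C@@H]1C[C@@H](O[Si](C)(C)C(C)(C)C)[C@@H]2C(=CCC[C@]2(C)C(=O)O[Si](C)(C)C(C)(C)C)C1=O | intermediate
19 | lithium C9=C10 enolate formed from 18 by hydride addition at C1 | C[C@@H]1C[C@@H](O[Si](C)(C)C(C)(C)C)[C@@H]2C(CCC[C@]2(C)C(=O)O[Si](C)(C)C(C)(C)C)=C1[O-].[Li+] | intermediate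
20 | tert-butyldimethylsilyl 6β-(tert-butyldimethylsilyloxy)-4α,8α-dimethyl-9-(trifluoromethylsulfonyloxy)-5α-bicyclo[4.4.0]dec-9(10)-ene-4β-carboxylate | C[C@@H]1C[C@@H](O[Si](C)(C)C(C)(C)C)[C@@H]2C(CCC[C@]2(C)C(=O)O[Si](C)(C)C(C)(C)C)=C1OS(=O)(=O)C(F)(F)F | intermediate
21 | (S)-malic acid | O[C@@H](CC(=O)O)C(=O)O | starting material
22 | [(2S,4S)-2-tert-butyl-5-oxo-1,3-dioxolan-4-yl]acetic acid (cis) | CC(C)(C)[C@H]1O[C@@H](CC(=O)O)C(=O)O1 | intermediate
23 | phenyl vinyl sulfoxide | C=CS(=O)c1ccccc1 | starting material
24 | dilithium salt of 22 (carboxylate and dioxolanone enolate) | CC(C)(C)[C@H]1OC(CC(=O)[O-])=C([O-])O1.[Li+].[Li+] | intermediate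
25 | [(2S,4R)-2-tert-butyl-5-oxo-4-[2-(phenylsulfinyl)ethyl]-1,3-dioxolan-4-yl]acetic acid (both configurations at sulfur) | CC(C)(C)[C@H]1O[C@@](CCS(=O)c2ccccc2)(CC(=O)O)C(=O)O1 | intermediate
26 | [(2S,4R)-2-tert-butyl-4-ethenyl-5-oxo-1,3-dioxolan-4-yl]acetic acid | CC(C)(C)[C@H]1O[C@@](C=C)(CC(=O)O)C(=O)O1 | intermediate
27 | mixed isobutyl carbonic anhydride of 26 | CC(C)(C)[C@H]1O[C@@](C=C)(CC(=O)OC(=O)OCC(C)C)C(=O)O1 | intermediate
28 | (2S,5R)-2-tert-butyl-5-ethenyl-5-(2-hydroxyethyl)-1,3-dioxolan-4-one | CC(C)(C)[C@H]1O[C@@](C=C)(CCO)C(=O)O1 | intermediate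
29 | (3R)-3-ethenyl-3-hydroxyoxolan-2-one | O[C@@]1(C=C)CCOC1=O | intermediate
30 | (3S)-3-[2-(9-borabicyclo[3.3.1]nonan-9-yl)ethyl]-3-hydroxyoxolan-2-one | O[C@@]1(CCB2C3CCCC2CCC3)CCOC1=O | intermediate
31 | tert-butyldimethylsilyl 6β-(tert-butyldimethylsilyloxy)-9-{2-[(3S)-3-hydroxy-2-oxooxolan-3-yl]ethyl}-4α,8α-dimethyl-5α-bicyclo[4.4.0]dec-9(10)-ene-4β-carboxylate | C[C@@H]1C[C@@H](O[Si](C)(C)C(C)(C)C)[C@@H]2C(CCC[C@]2(C)C(=O)O[Si](C)(C)C(C)(C)C)=C1CC[C@]1(O)CCOC1=O | intermediate
32 | 6β-(tert-butyldimethylsilyloxy)-9-{2-[(3S)-3-hydroxy-2-oxooxolan-3-yl]ethyl}-4α,8α-dimethyl-5α-bicyclo[4.4.0]dec-9(10)-ene-4β-carboxylic acid | C[C@@H]1C[C@@H](O[Si](C)(C)C(C)(C)C)[C@@H]2C(CCC[C@]2(C)C(=O)O)=C1CC[C@]1(O)CCOC1=O | intermediate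
33 | chloromethyl chlorosulfate | ClCOS(=O)(=O)Cl | starting material
34 | chloromethyl ester of 32 (C9=C10 olefin, 6β-silyl ether, (S)-hydroxy lactone arm) | C[C@@H]1C[C@@H](O[Si](C)(C)C(C)(C)C)[C@@H]2C(CCC[C@]2(C)C(=O)OCCl)=C1CC[C@]1(O)CCOC1=O | intermediate
35 | acyloxymethyl cation derived from 34, as its triflate | C[C@@H]1C[C@@H](O[Si](C)(C)C(C)(C)C)[C@@H]2C(CCC[C@]2(C)C(=O)O[CH2+])=C1CC[C@]1(O)CCOC1=O.[O-]S(=O)(=O)C(F)(F)F | intermediate
36 | tertiary C9 cation with the 19,20-lactone closed (C20 β), as its triflate | C[C@@H]1C[C@@H](O[Si](C)(C)C(C)(C)C)[C@@H]2[C@]3(CCC[C@]2(C)C(=O)OC3)[C+]1CC[C@]1(O)CCOC1=O.[O-]S(=O)(=O)C(F)(F)F | intermediate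
37 | 6-O-tert-butyldimethylsilyl ether of the target | C[C@@H]1C[C@@H](O[Si](C)(C)C(C)(C)C)[C@@H]2[C@]3(CCC[C@]2(C)C(=O)OC3)[C@@]12CC[C@@]1(CCOC1=O)O2 | intermediate
38 | (13S)-9α,13-epoxy-6β-hydroxylabdane-19,20:16,15-diolide (CNP0393616.1) | C[C@@H]1C[C@@H](O)[C@@H]2[C@]3(CCC[C@]2(C)C(=O)OC3)[C@@]12CC[C@@]1(CCOC1=O)O2 | target

Total step count: 19. Longest linear sequence: 15 steps (steps 1–11 and 16–19).

Steps most likely to fail

First, step 18, the step that carries the new method. The cascade may be diverted by proton loss from the C9 cation, by quenching of the cationic carbon at oxygen instead of at C10, or by acid-induced protonation of the olefin followed by lactonisation of the carboxyl onto C10. The fallback uses known reactions; it sets out from acid 32 and comes back to the route at 37. Simmons–Smith cyclopropanation (Et2Zn, CH2I2, CH2Cl2, 0 °C), in which the zinc carboxylate at C19 carries the carbenoid to the β face, would give the 9β,10β-methano derivative of acid 32 F1. Hg(O2CCF3)2 then opens the cyclopropane at C20 with backside entry of the C13 hydroxyl at C9 (the β-oriented carboxyl cannot reach C10 from behind), and aqueous NaCl gives the 20-chloromercurio 9α,13-epoxy acid F2. Oxidative demercuration (NaBH4, O2, DMF) gives the 20-hydroxy 9α,13-epoxy acid F3, and carbodiimide lactonisation of the latter closes the δ-lactone to give 37.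

Second, step 16. Oxidative addition and transmetalation at the congested tetrasubstituted triflate may be slower than hydrolysis of the triflate or protodeboronation of the alkylborane. The fallback changes the nucleophile to an organozinc; it sets out from 29 and comes back to the route at 32. Borane 30, made from 29 as in step 16, is iodinated (I2, NaOMe, MeOH, 0 °C) to (3R)-3-hydroxy-3-(2-iodoethyl)oxolan-2-one F4, and the hydroxyl is capped (Me3SiCl, imidazole) to give (3R)-3-(2-iodoethyl)-3-(trimethylsilyloxy)oxolan-2-one F5. Zinc insertion (Zn, LiCl, THF) gives {2-[(3R)-2-oxo-3-(trimethylsilyloxy)oxolan-3-yl]ethyl}zinc iodide F6, and Negishi coupling with 20 (Pd(OAc)2, SPhos, THF/DMA, 40 °C) gives the 13-O-trimethylsilyl ether of 31 F7. Aqueous acetic acid then removes the trimethylsilyl ether and the silyl ester and gives 32.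

Third, step 3. Facial or regiochemical discrimination by the chiral catalyst may be poor for a 1,4-disubstituted diene, and the strong acid may ionise the allylic silyl ether. The fallback replaces asymmetric catalysis by resolution; it sets out from 3 and 4 and comes back to the route at 7. Cycloaddition promoted by BF3·OEt2 (CH2Cl2, −78 °C), which binds the same carbonyl, gives the racemic form of adduct 5 F8, and the conditions of step 4 convert it into the racemic form of triol 7 F9. Lipase-catalysed acylation of the primary hydroxyl (Burkholderia cepacia lipase, vinyl acetate) separates the enantiomers. The required enantiomer is obtained directly as 7 or, if it is the faster-reacting one, as the 19-O-acetate of triol 7 F10, which K2CO3 in MeOH converts into 7.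

Further compounds

F1 | step 18 | 9β,10β-methano derivative of acid 32 | C[C@@H]1C[C@@H](O[Si](C)(C)C(C)(C)C)[C@@H]2[C@@]3(CCC[C@]2(C)C(=O)O)C[C@@]13CC[C@]1(O)CCOC1=O
F2 | step 18 | 20-chloromercurio 9α,13-epoxy acid | C[C@@H]1C[C@@H](O[Si](C)(C)C(C)(C)C)[C@@H]2[C@@](CCC[C@]2(C)C(=O)O)(C[Hg]Cl)[C@@]12CC[C@@]1(CCOC1=O)O2
F3 | step 18 | 20-hydroxy 9α,13-epoxy acid | C[C@@H]1C[C@@H](O[Si](C)(C)C(C)(C)C)[C@@H]2[C@@](CCC[C@]2(C)C(=O)O)(CO)[C@@]12CC[C@@]1(CCOC1=O)O2
F4 | step 16 | (3R)-3-hydroxy-3-(2-iodoethyl)oxolan-2-one | O[C@@]1(CCI)CCOC1=O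
F5 | step 16 | (3R)-3-(2-iodoethyl)-3-(trimethylsilyloxy)oxolan-2-one | C[Si](C)(C)O[C@@]1(CCI)CCOC1=O
F6 | step 16 | {2-[(3R)-2-oxo-3-(trimethylsilyloxy)oxolan-3-yl]ethyl}zinc iodide | C[Si](C)(C)O[C@@]1(CC[Zn]I)CCOC1=O
F7 | step 16 | 13-O-trimethylsilyl ether of 31 | C[C@@H]1C[C@@H](O[Si](C)(C)C(C)(C)C)[C@@H]2C(CCC[C@]2(C)C(=O)O[Si](C)(C)C(C)(C)C)=C1CC[C@]1(O[Si](C)(C)C)CCOC1=O
F8 | step 3 | racemic form of adduct 5 (relative configuration shown) | CC1=CC(=O)[C@@H]2[C@H](C1=O)[C@H]([Si](CC)(CC)CC)C=C[C@@H]2CO[Si](CC)(CC)CC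
F9 | step 3 | racemic form of triol 7 (relative configuration shown) | CC1=C[C@@H](O)[C@@H]2[C@H]([C@H]1O)[C@H]([Si](CC)(CC)CC)C=C[C@@H]2CO
F10 | step 3 | 19-O-acetate of triol 7 | CC1=C[C@@H](O)[C@@H]2[C@H]([C@H]1O)[C@H]([Si](CC)(CC)CC)C=C[C@@H]2COC(C)=O
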